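The numbers in the tables were generated by integration for substances that don't exist; the scatter is artificial.

In a one-step world every Ty lost turns up as Qo, and the two columns of a run add up to the charge.

| setting | west | north-west | delta | epsilon | theta | zeta |
|---|---|---|---|---|---|---|
| Ty | 0.020 M | 0.020 M | 0.020 M | 0.020 M | 0.020 M | 0.020 M (fed, over 15.0 h) |
| Dx | 1 equiv | 1.5 equiv | 1.00 equiv | 1.00 equiv (fed, over 15.0 h) | 1.00 equiv | 1.00 equiv |
| Ji | 1.4 mol% | 1.4 mol% | 1.4 mol% | 1.4 mol% | 1.4 mol% | 1.4 mol% |
| remark | run made earlier | run made earlier | a closed flask charged with all of it at once and left for 15 h | a stirred flask in which Dx is dosed at a steady rate over 15.0 h without added volume, worked up at 15 h | one stirred flow tank at steady state, fed with the mixture as stated, mean residence time 15 h | all but Ty at the start; Ty goes in evenly over 15.0 h, the run ends at 15 h |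
| time |  |  | 15 h | 15 h |  | 15 h |

| run | time / h | Qo / % | Ty / % |
|---|---|---|---|
| west | 0.667 | 2.8 | 95.2 |
| west | 2.00 | 10.9 | 90.3 |
| west | 3.00 | 15.8 | 83.6 |
| west | 5.00 | 20.6 | 74.9 |
| west | 6.00 | 24.9 | 71.5 |
| west | 10.0 | 34.3 | 56.8 |
| north-west | 0.333 | 2.5 | 98.7 |
| north-west | 0.667 | 3.8 | 96.3 |
| north-west | 1.00 | 3.0 | 95.8 |
| north-west | 1.50 | 5.7 | 92.9 |
| north-west | 2.50 | 11.0 | 89.2 |
| north-west | 5.00 | 19.0 | 79.5 |

(readings scatter by 1 percentage point)

- in percentages every species weighs as the Ty in it: one Ze counts as two
- the stated concentrations are those of everything mixed, before any reaction; amounts are the same in each set-up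
- the numbers in the tables scatter by 1 percentage point (one standard deviation)
- what may be going on: Ty + Ji <-> TyJi; TyJi <-> Ji + Qo; Dx + Ji <-> DxJi; DxJi -> Ji + Ja; Ty + Qo -> Ze
- the feed brings no volume worth counting
- the earlier runs were made in a closed, stirred flask

* order of the set-ups by the amount of Qo at the outlet or at the end, in percent of the Ty put in, highest first (delta / epsilon / theta / zeta)
* amount of Qo at the outlet or at the end, in percent of the Ty put in, delta
* amount of Qo at the outlet or at the end, in percent of the Ty put in, epsilon
* amount of Qo at the outlet or at the end, in percent of the Ty put in, theta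
* amount of Qo at the outlet or at the end, in percent of the Ty put in, zeta

West does not add up: at 10.0 h Ty has lost 43.2% and Qo stands at 34.3%, a gap of 8.90%, with each reading scattering by 1 percentage point. I take this gap as Ze, made by Ty + Qo.

What ties Ze to Qo? As an approximation I neglect the way back from Qo towards Ty and hold free Ji steady; then the rate of that step and the rate of making Qo both carry [Ty], so dividing one by the other removes [Ty] and time, and the ratio is [Qo] over a fixed level. Summed up while Qo is small against that level, Ze in percent is Qo squared over it. West therefore reads 132% for S, the level of Qo, in percent of the Ty charged, at which Ty + Qo takes Qo as fast as Ty gives it, a selectivity factor of a kind.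

How much Ty goes? West's Ty falls with a pseudo-first-order constant of 0.0566 h⁻¹. Delta then keeps 42.8% of its Ty, and S splits the loss into 43.1% Qo plus Ze. In zeta Ty enters evenly, which leaves 67.4% Ty, and the same split gives 27.1% Qo. The theta tank keeps 54.1% Ty, but all of it sits at outlet Qo, so Ze per Qo stands at its end value throughout, and I get 29.3% Qo.

Does feeding Dx help? North-west, with 1.5 equiv of Dx, kept more Ty at 5.00 h than west did, 79.5% against 74.9%. Epsilon starts without Dx, so I put it above delta, without a figure. My order is epsilon, delta, theta, zeta, with theta ahead of zeta by 2.2 points.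

The forecast has epsilon > delta > theta > zeta, with delta 42%, epsilon 52%, theta 32% and zeta 28%, starting from “Ty loss exceeds Qo gain”; its theta stands above mine.

The flasks give epsilon > delta > theta > zeta: delta 42.6%, epsilon 46.0%, theta 30.8%, zeta 27.5%.

    Ty + Ji ⇌ TyJi (K = 17.0 L mol⁻¹, k = 310 L mol⁻¹ h⁻¹)
    TyJi ⇌ Ji + Qo (K = 0.210 M, k = 170 h⁻¹)
    Dx + Ji ⇌ DxJi (K = 20.0 L mol⁻¹, k = 9400 L mol⁻¹ h⁻¹)
    DxJi → Ji + Ja (k = 2.10 h⁻¹)
    Ty + Qo → Ze (k = 1.50 L mol⁻¹ h⁻¹)

At 46.0% Qo, S ties epsilon to 16.0% Ze, and epsilon holds 15.3%. In a neighbour of epsilon with 0.84 mol% of Ji, I scale S with the loading to 79.3%; its 33.5% Qo then calls for 14.2% Ze, and that flask holds 12.8%. Epsilon is not at rest at 15 h, with 39% of its Ty and 93% of its Dx still there. Left until 150 h, it falls to 7.98% Ty and 26.5% Dx, its Qo drops to 30.9%, and Ze reaches 61.1%, against the 7.23% that S, which neglects the way back, gives for that Qo.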